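## Analysis of the target

The target is a cis-fused decalin, numbered here in the terpenoid way (ring A: C1–C5 and C10; ring B: C5–C10), with an exocyclic methylidene on C8 and, on C9, a CH2 group (C11) bound to C3′ of a fully substituted 2-methoxy-4-pyranone that carries a methyl ester. C3 is a secondary carbinol, and the quaternary C4 carries a methyl group and a CH2CH2C(CH3)2–O–CHO chain. The five stereocentres are (3S,4R,5R,9S,10S); with α defined as the face of the angular C10 methyl, H5 and the C4 methyl are α, and the C3 hydroxyl, the C4 side chain and C11 are β. The sensitive groups are the tertiary formate (lost to base, nucleophiles and strong hydrides), the methoxypyranone (a vinylogous carbonate), the exocyclic alkene (acid-induced migration) and the free secondary alcohol, which must be kept apart from the tertiary one. The synthesis is hard because two quaternary carbons (C4, C10) flank the ring fusion, the fusion is cis with an angular methyl, the C3 oxygen is cis to ring B, and a secondary and a tertiary alcohol must be told apart at the end. The strategy rests on the bond pair C5–C10 and C8–C9: C10 bears a methyl and is next to C1, and C5 is the ring-fusion CH next to C4. An isopropenyl ketone (C9=C10, C1 as carbonyl) and an (E)-diene C5=C6–C7=C8 hung on C4 therefore close both rings in one cycloaddition, with C4 and C3 set beforehand on an open chain.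

## Retrosynthetic reasoning

**C3 and the formate (40 back to 36).** The C3–H bond is cut last: 40 comes from keto formate 39 by a reagent-controlled reduction. The ketone serves as the protecting group for C3 while the tertiary alcohol of 38 is formylated, so no secondary/tertiary differentiation is needed. 38 comes from diol 37 by oxidation of the only oxidisable hydroxyl, and 37 from the bis-silyl ether 36. C3 is rebuilt late because the cycloaddition below needs the unnatural C3 configuration.

**C8 methylidene and the pyranone (36 back to 29 and 32).** The C8=CH2 bond is cut to ketone 35, which comes from enone 34 by saturation of C6=C7. The methoxy group of the pyranone is cut to hydroxypyranone 33. The C11–C3′ bond of 33 is cut as a conjugate addition of hydroxypyranone 32, a cyclic 1,3-dicarbonyl nucleophile, to the exocyclic dienone 29. This cut is chosen over an alkylation with a halomethyl pyranone because C11 is then already on C9 when C9 becomes a stereocentre. The last event at C9 is a protonation from the convex face, which gives the required β-C11. 32 is made in one step from 30 and 31.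

**C9–C11 and the C8 oxygen (29 back to 24).** C11 is cut from C9 as a one-carbon iminium electrophile added to the cross-conjugated enolate of enone 25. The enone is needed because it leaves C9 as the only enolisable position. 25 comes from alkene 24 by oxidation of the allylic methylene C8, which the C6=C7 alkene left by the cycloaddition activates.

**C1 oxygen (24 back to 21).** The carbonyl that activated the dienophile is removed from octalone 21 by reduction to 22, acylation to 23 and radical deoxygenation. These three steps are the cost of placing the activating group inside the tether.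

**Both rings (21 back to 20).** C5–C10 and C8–C9 are cut together, which opens 21 to the trienone 20. This cut removes two rings, two C–C bonds and two stereocentres (C5, C10). It leaves an open chain on which the contiguous C3 and C4 can be made by enolate chemistry. In the endo transition state ring A is a chair with C6 axial at C5 and the dienophile methyl axial at C10. An oxygen of the natural configuration at C3 is cis to C6 and would be 1,3-diaxial to the diene. The cycloaddition is therefore planned on the C3 epimer (3R), whose silyl ether is equatorial exactly when the C4 methyl, and not the C4 chain, lies syn to the C10 methyl. C3 and C4 then work in the same sense.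

**C2–C3 (20 back to 15 and 16).** The silyl ether 20 comes from aldol 19. The C2–C3 bond is cut as the boron aldol addition of methyl ketone 16 to the non-enolisable aldehyde 15, with the chiral ligands on boron setting C3.

**C4 (15 back to 11 and 4).** 15 comes from alcohol 14, and 14 from imide 13 by reductive removal of the auxiliary. The C4–CH2 bond of 13 is cut as the α-alkylation of the extended enolate of dienoyl imide 11 with triflate 4. This one bond formation creates the quaternary centre and the (E)-diene together. 11 comes from acid 8 and auxiliary 9, 8 from ester 7, and 7 from 5 and 6 by olefination. 4 comes from diol 1 through 2 and 3.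

## Alternatives that were turned down

**Alternative 1:** The disconnection is C5–C6. In the forward step the primary C6 radical generated from iodo dienone A2 adds 6-exo to one of the two enone arms of A2 and gives the cis-fused enone A1.
- For it: A1 already holds the C8 methylidene and a C9–CH2O substituent, the part on which the chosen route spends six steps. The cis fusion follows from the ring-closure geometry, and the angular methyl comes from a simple aromatic precursor. On ring B this plan is stronger.
- Against it: ring A of A1 is a bare enone. C4 is a CH2 that must receive both the methyl and the side chain by two enolate alkylations next to the ring fusion, where the order of introduction, not the need of the target, fixes the configuration. The choice between the two diastereotopic enone arms of A2 depends on its single C9 stereocentre, which must first be made enantioselectively. The C1=C2 alkene must be removed and C3 reduced.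
- Comparison: the chosen route builds C4 on an open chain, where it is reliable, and uses C4 and C3 to control the ring fusion. It pays with the removal of the C1 oxygen and the later build-up of C8/C9.

**Alternative 2:** The disconnection is C9–C11 and C11–C3′ in one operation. Hydroxypyranone 32, the same building block as in the chosen route, condenses with formaldehyde A5 to the methylidene pyrandione A6, which is captured at its terminus by the C8–C9 silyl enol ether A4. Hydrolysis gives ketone A3.
- For it: it is convergent, uses the natural nucleophilicity of C3′ and needs no halomethyl pyranone. For this union it is one step shorter than the chosen sequence of methylenation and conjugate addition, so on this point it is at least as strong.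
- Against it: it is a plan for the appendage and not for the decalin, and it needs the regiodefined enol ether A4. The acceptor A6 tends to take up a second molecule of 32. The C9–C11 bond forms by attack of the electrophile on the convex face of A4, which puts C11 cis to the C10 methyl, so C9 must then be epimerised. O-methylation and methylenation of A3 still follow.
- Comparison: the chosen route keeps the same polarity in stepwise form, with protonation as the last event at C9. It also supplies what this alternative lacks, a controlled entry to the cis-decalin.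

**Alternative 3:** The disconnection is C4–C5 and C1–C10. Under a chiral Lewis acid the silyloxy diene A9 adds across the alkene of 2-methylcyclohex-2-enone A8 and gives the cis-fused adduct A7.
- For it: absolute configuration comes from a catalyst, the cis fusion is automatic, the angular methyl comes from a cheap enone, and the C3 oxygen is present at once. In catalytic economy it is stronger than an auxiliary plus a chiral borane.
- Against it: A8 is a weak, trisubstituted dienophile. In A7 C4 is still a CH bearing an ester, so the quaternary centre must be made by alkylation on the concave-convex bicycle, and the ester must be reduced to a methyl. The ring B carbonyl of A7 sits at C9, where the target has the CH–CH2 link, and not at C8, so the oxygen must be moved.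
- Comparison: the chosen cycloaddition needs more steps before the key step, but delivers C4 complete and leaves an alkene that gives access to C8.

Key step: step 12

Assumption: the facial senses of the auxiliary-controlled alkylation (step 7) and of the borane-controlled aldol (step 10) are assigned from the accepted models; if either proved opposite, the antipodal auxiliary or borane would be used with no other change.

## Route

Step 1
Reactants: 1 3-methylbutane-1,3-diol
Product: 2 2-methyl-2,4-bis(triethylsilyloxy)butane
Conditions: TESOTf (2.3 equiv), 2,6-lutidine, CH2Cl2, −78 to 0 °C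
Reagents that add atoms: triethylsilyl trifluoromethanesulfonate, CC[Si](CC)(CC)OS(=O)(=O)C(F)(F)F
Why: Silyl triflate with a hindered base silylates the primary and the tertiary hydroxyl; both are silylated because the tertiary one cannot be silylated selectively.

Step 2
Reactants: 2 2-methyl-2,4-bis(triethylsilyloxy)butane
Product: 3 3-methyl-3-(triethylsilyloxy)butan-1-ol
Conditions: PPTS (0.1 equiv), MeOH/CH2Cl2, 0 °C
Reagents that add atoms: none
Why: Acid-catalysed methanolysis of silyl ethers follows steric access, so the primary ether should cleave well before the tertiary one.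

Step 3
Reactants: 3 3-methyl-3-(triethylsilyloxy)butan-1-ol
Product: 4 3-methyl-3-(triethylsilyloxy)butyl trifluoromethanesulfonate
Conditions: Tf2O, 2,6-lutidine, CH2Cl2, −78 °C; cold aqueous work-up, used at once
Reagents that add atoms: trifluoromethanesulfonic anhydride, O=S(=O)(OS(=O)(=O)C(F)(F)F)C(F)(F)F
Why: Sulfonylation of a primary alcohol; the triflate is chosen because sodium imide enolates react poorly with unactivated primary iodides but readily with primary triflates at −78 °C.

Step 4
Reactants: 5 (E)-but-2-enal, 6 ethyl 2-(triphenylphosphoranylidene)propanoate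
Product: 7 ethyl (2E,4E)-2-methylhexa-2,4-dienoate
Conditions: CH2Cl2, rt
Reagents that add atoms: none
Why: Wittig olefination with a stabilised, α-branched ylide, which should give the (E)-trisubstituted alkene; the (E)-alkene of the aldehyde is retained.

Step 5
Reactants: 7 ethyl (2E,4E)-2-methylhexa-2,4-dienoate
Product: 8 (2E,4E)-2-methylhexa-2,4-dienoic acid
Conditions: LiOH, THF/MeOH/H2O, rt; then aqueous HCl
Reagents that add atoms: lithium hydroxide, [Li+].[OH-]
Why: Ester saponification; the dienoate has no base-sensitive stereocentre.

Step 6
Reactants: 8 (2E,4E)-2-methylhexa-2,4-dienoic acid, 9 (4S)-4-(propan-2-yl)-1,3-oxazolidin-2-one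
Product: 11 (4S)-3-[(2E,4E)-2-methylhexa-2,4-dienoyl]-4-(propan-2-yl)-1,3-oxazolidin-2-one, via pivalic mixed anhydride 10 (not isolated)
Conditions: PivCl, Et3N, THF, −20 °C; then 9, LiCl, −20 °C to rt
Reagents that add atoms: none
Why: N-acylation of the oxazolidinone through the mixed pivalic anhydride, the standard way to make unsaturated imides without conjugate addition.

Step 7
Reactants: 11 (4S)-3-[(2E,4E)-2-methylhexa-2,4-dienoyl]-4-(propan-2-yl)-1,3-oxazolidin-2-one, 4 3-methyl-3-(triethylsilyloxy)butyl trifluoromethanesulfonate
Product: 13 (4S)-3-[(2R,3E)-2-methyl-2-[3-methyl-3-(triethylsilyloxy)butyl]hexa-3,5-dienoyl]-4-(propan-2-yl)-1,3-oxazolidin-2-one, via sodium trienolate 12 (not isolated)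
Conditions: NaN(SiMe3)2, THF, −78 °C; then 4, −78 to −40 °C
Reagents that add atoms: none
Why: Deconjugative α-alkylation of an extended imide enolate: the base removes a proton from the terminal methyl, and trienolate 12 reacts with the hard primary triflate at the α-carbon, which creates the quaternary C4 and the (E)-diene at once. The isopropyl group of the auxiliary shields one face; with the (S)-auxiliary and the α-methyl cis to the enolate oxygen the electrophile should enter to give the (R)-centre.

Step 8
Reactants: 13 alkylated imide
Product: 14 (2R,3E)-2-methyl-2-[3-methyl-3-(triethylsilyloxy)butyl]hexa-3,5-dien-1-ol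
Conditions: LiBH4, MeOH (1 equiv), Et2O, 0 °C
Reagents that add atoms: none
Why: Reductive cleavage of the N-acyl oxazolidinone; the small borohydride attacks the exocyclic carbonyl, the auxiliary is recovered, and the quaternary centre cannot epimerise.

Step 9
Reactants: 14 dienol
Product: 15 (2R,3E)-2-methyl-2-[3-methyl-3-(triethylsilyloxy)butyl]hexa-3,5-dienal
Conditions: Dess–Martin periodinane, NaHCO3, CH2Cl2, rt
Reagents that add atoms: none
Why: Buffered Dess–Martin oxidation of a neopentyl primary alcohol; the aldehyde has no α-hydrogen and the silyl ether and diene are untouched.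

Step 10
Reactants: 15 dienal, 16 3-methylbut-3-en-2-one
Product: 19 (5R,6R,7E)-5-hydroxy-2,6-dimethyl-6-[3-methyl-3-(triethylsilyloxy)butyl]deca-1,7,9-trien-3-one, via enol borinate 17 (not isolated), via boron aldolate 18 (not isolated)
Conditions: (−)-Ipc2BCl, Et3N, Et2O, 0 °C; then 15, −78 to −20 °C; H2O2, pH 7 buffer, MeOH, 0 °C
Reagents that add atoms: none
Why: Boron aldol addition of a methyl ketone through its enol diisopinocampheylborinate to a non-enolisable aldehyde. The (−)-borane, made from (+)-α-pinene, should direct attack to the Re face and give the (R)-carbinol at the future C3, the epimer that the cycloaddition needs.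

Step 11
Reactants: 19 hydroxy trienone
Product: 20 (5R,6R,7E)-5-(tert-butyldimethylsilyloxy)-2,6-dimethyl-6-[3-methyl-3-(triethylsilyloxy)butyl]deca-1,7,9-trien-3-one
Conditions: TBSOTf, 2,6-lutidine, CH2Cl2, −78 °C
Reagents that add atoms: tert-butyldimethylsilyl trifluoromethanesulfonate, CC(C)(C)[Si](C)(C)OS(=O)(=O)C(F)(F)F
Why: Silylation of a hindered β-hydroxy ketone at low temperature, which avoids retro-aldol cleavage and dehydration; the trienone is used at once and kept cold.

Step 12
Reactants: 20 silyloxy trienone
Product: 21 cis-fused octalone (C1 ketone, C6=C7; 3α-OTBS, 4α-methyl, 5α-H, 10α-methyl)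
Conditions: MeAlCl2 (1.1 equiv), CH2Cl2, −78 to −30 °C
Reagents that add atoms: none
Why: MeAlCl2 binds the C1 carbonyl and the s-cis enone adds across the (E)-diene in a concerted, asynchronous [4+2] cycloaddition with C8–C9 bonding ahead of C5–C10; this is the known behaviour of Lewis-acid-promoted intramolecular Diels–Alder reactions of 1,7,9-decatrien-3-ones. Ring B is the cyclohexene formed by the cycloaddition itself, and ring A is closed at the same time by the four-atom tether C1–C4 in the fused mode, the only mode this tether length allows. C5 and C10 are created together: the endo transition state, with the tether carbonyl under the diene, puts H5 and the C10 methyl cis, and the (E)-geometry of C5=C6 is transferred to C5. In that transition state ring A is a chair with C6 axial at C5 and the dienophile methyl axial at C10, so a C3 substituent cis to C6 would be 1,3-diaxial to the diene. The (3R)-silyl ether is equatorial only when the diene adds to the face that places the C4 methyl, and not the C4 chain, syn-axial to the C10 methyl, and that is the face required, so C3 and C4 are matched. The step needs endo over exo selectivity, which the Lewis acid and the carbonyl inside the tether favour, and diene-face selectivity, which C3 and C4 secure. The quaternary C4 also speeds ring closure (gem-dialkyl effect).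

Step 13
Reactants: 21 cis-fused octalone
Product: 22 C1 alcohol of 21 (both C1 epimers)
Conditions: NaBH4, MeOH/THF, 0 °C to rt
Reagents that add atoms: none
Why: Borohydride reduction of a ketone with one quaternary α-carbon; the C1 configuration is irrelevant because the centre is removed two steps later.

Step 14
Reactants: 22 C1 alcohol
Product: 23 O-phenyl thionocarbonate of 22
Conditions: PhOC(S)Cl, pyridine, DMAP (cat.), CH2Cl2, rt
Reagents that add atoms: O-phenyl chlorothionoformate, S=C(Cl)Oc1ccccc1
Why: Acylation under non-anionic conditions gives the radical precursor without forming the C1 alkoxide, which could take over the silyl group from the 1,3-related C3 oxygen.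

Step 15
Reactants: 23 thionocarbonate
Product: 24 cis-octalin (C1 methylene, C6=C7; 3α-OTBS)
Conditions: Bu3SnH, AIBN (cat.), toluene, 100 °C
Reagents that add atoms: none
Why: Barton–McCombie deoxygenation of a secondary thionocarbonate; the stannane is kept concentrated enough for hydrogen transfer to outrun addition of the C1 radical to the C6=C7 alkene.

Step 16
Reactants: 24 cis-octalin
Product: 25 enone (C8 ketone, C6=C7)
Conditions: Rh2(cap)4 (cap = caprolactamate, 1 mol %), tBuOOH, K2CO3, CH2Cl2, rt
Reagents that add atoms: tert-butyl hydroperoxide, CC(C)(C)OO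
Why: Catalytic allylic oxidation by tert-butylperoxyl radicals: hydrogen abstraction should prefer the C8 methylene over the C5 methine, which is buried between two quaternary carbons. The allyl radical is oxygenated at its less hindered C8 end, and the peroxide collapses to the conjugated enone.

Step 17
Reactants: 25 enone
Product: 29 exocyclic dienone (C8 ketone, C6=C7, C9=C11H2), via lithium dienolate 26 (not isolated), via Mannich base 27 (not isolated), via ammonium iodide 28 (not isolated)
Conditions: LiN(iPr)2, THF, −78 °C; CH2=NMe2+ I−, −78 °C to rt; MeI, CH2Cl2, rt; DBU, rt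
Reagents that add atoms: N,N-dimethylmethyleneiminium iodide, C=[N+](C)C.[I-]
Why: Kinetic deprotonation of the enone can only occur at C9; a Mannich reaction with the iminium salt, quaternisation and base-induced elimination form the α-methylene ketone (known α-methylenation sequence). The dienone is used without delay.

Step 18
Reactants: 30 methyl acetoacetate, 31 malonyl dichloride
Product: 32 methyl 4-hydroxy-6-methyl-2-oxo-2H-pyran-5-carboxylate
Conditions: CH2Cl2, rt to 40 °C
Reagents that add atoms: none
Why: C-acylation of the keto ester at its central carbon by the diacid chloride, followed by enol lactonisation with the second acyl chloride, is the known route to 5-acyl-4-hydroxy-2-pyranones.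

Step 19
Reactants: 29 exocyclic dienone, 32 hydroxypyranone
Product: 33 Michael adduct (C8 ketone, C6=C7, 9β-CH2–(4-hydroxy-2-pyranon-3-yl))
Conditions: Et3N (0.2 equiv), CH2Cl2, rt
Reagents that add atoms: none
Why: Michael addition of the soft C3′ carbon of the cyclic 1,3-dicarbonyl to the unhindered exocyclic methylene, which is far more reactive than the ring enone. The resulting dienolate is protonated at C9 on the convex α face, anti to the pseudo-axial C1–C10 bond, so C11 becomes equatorial and trans to the C10 methyl, which is also the more stable epimer.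

Step 20
Reactants: 33 Michael adduct
Product: 34 methoxypyranone enone
Conditions: MeOTf, 2,6-di-tert-butyl-4-methylpyridine, CH2Cl2, 0 °C to rt
Reagents that add atoms: methyl trifluoromethanesulfonate, COS(=O)(=O)C(F)(F)F
Why: A hard methylating agent attacks the most basic site of the neutral hydroxypyranone, the lactone carbonyl oxygen, and loss of the O4 proton gives the 2-methoxy-4-pyranone (known O-methylation mode). The C4′ hydroxyl is hydrogen-bonded to the ester and less nucleophilic, and the hindered base removes TfOH so that the silyl ethers survive.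

Step 21
Reactants: 34 methoxypyranone enone
Product: 35 saturated C8 ketone
Conditions: H2 (1 atm), Pd/C, EtOAc, rt
Reagents that add atoms: none
Why: Hydrogenation of the disubstituted enone alkene; the tetrasubstituted pyranone double bonds are not reduced at this pressure, and no stereocentre is formed or lost.

Step 22
Reactants: 35 saturated C8 ketone
Product: 36 C8 methylidene compound (3α-OTBS, tertiary OTES)
Conditions: Zn, CH2Br2, TiCl4, THF, 0 °C (pre-formed reagent); then 35, CH2Cl2, rt
Reagents that add atoms: dibromomethane, BrCBr
Why: Takai–Lombardo methylenation: the non-basic gem-dimetallic reagent converts the hindered ketone without epimerising C9 and leaves the ester and pyranone carbonyls alone. Partial loss of the triethylsilyl group here would not matter, since the next step removes both silyl groups.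

Step 23
Reactants: 36 C8 methylidene compound
Product: 37 diol (3α-OH, tertiary OH)
Conditions: HF·pyridine, pyridine, THF, 0 °C to rt
Reagents that add atoms: none
Why: Fluoride cleaves both silyl ethers; the pyridine buffer keeps the exocyclic alkene and the methoxypyranone intact.

Step 24
Reactants: 37 diol
Product: 38 hydroxy ketone (C3 ketone, tertiary OH)
Conditions: Dess–Martin periodinane, NaHCO3, CH2Cl2, rt
Reagents that add atoms: none
Why: Dess–Martin oxidation, in which only the secondary alcohol can be oxidised; this removes the unnatural C3 configuration and masks C3 for the formylation.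

Step 25
Reactants: 38 hydroxy ketone
Product: 39 keto formate
Conditions: acetic formic anhydride, pyridine, DMAP (cat.), CH2Cl2, 0 °C to rt
Reagents that add atoms: acetic formic anhydride, CC(=O)OC=O
Why: Acyl transfer from the mixed anhydride, which hands over its formyl group, the less hindered and more electrophilic acyl, to the tertiary alcohol; no other hydroxyl is present.

Step 26
Reactants: 39 keto formate
Product: 40 target, (3S,4R,5R,9S,10S)
Conditions: (R)-2-methyl-CBS-oxazaborolidine (1 equiv), catecholborane, toluene, −78 to −40 °C
Reagents that add atoms: none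
Why: CBS reduction: the oxazaborolidine binds the carbonyl oxygen anti to the quaternary C4 and delivers hydride to the α face, giving the (3S), β-alcohol. Reagent control is used because both faces are hindered (β by C6, α by the C4 methyl), and catecholborane at low temperature spares the formate, the esters and the alkene.

## Compound list

In the decalin names, α is the face of the C10 methyl; absolute configuration is as in the SMILES.

1 | 3-methylbutane-1,3-diol | CC(C)(O)CCO | starting material
2 | 2-methyl-2,4-bis(triethylsilyloxy)butane | CC(C)(CCO[Si](CC)(CC)CC)O[Si](CC)(CC)CC | intermediate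
3 | 3-methyl-3-(triethylsilyloxy)butan-1-ol | CC(C)(CCO)O[Si](CC)(CC)CC | intermediate
4 | 3-methyl-3-(triethylsilyloxy)butyl trifluoromethanesulfonate | CC(C)(CCOS(=O)(=O)C(F)(F)F)O[Si](CC)(CC)CC | intermediate
5 | (E)-but-2-enal (crotonaldehyde) | C/C=C/C=O | starting material
6 | ethyl 2-(triphenylphosphoranylidene)propanoate | CCOC(=O)C(C)=P(c1ccccc1)(c1ccccc1)c1ccccc1 | starting material
7 | ethyl (2E,4E)-2-methylhexa-2,4-dienoate | C/C=C/C=C(\C)C(=O)OCC | intermediate
8 | (2E,4E)-2-methylhexa-2,4-dienoic acid | C/C=C/C=C(\C)C(=O)O | intermediate
9 | (4S)-4-(propan-2-yl)-1,3-oxazolidin-2-one | CC(C)[C@H]1COC(=O)N1 | starting material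
10 | (2E,4E)-2-methylhexa-2,4-dienoic pivalic anhydride | C/C=C/C=C(\C)C(=O)OC(=O)C(C)(C)C | intermediate
11 | (4S)-3-[(2E,4E)-2-methylhexa-2,4-dienoyl]-4-(propan-2-yl)-1,3-oxazolidin-2-one | C/C=C/C=C(\C)C(=O)N1[C@@H](C(C)C)COC1=O | intermediate
12 | sodium trienolate of 11 (enolate oxygen cis to the α-methyl) | C=C/C=C/C(C)=C(/[O-])N1[C@@H](C(C)C)COC1=O.[Na+] | intermediate
13 | (4S)-3-[(2R,3E)-2-methyl-2-[3-methyl-3-(triethylsilyloxy)butyl]hexa-3,5-dienoyl]-4-(propan-2-yl)-1,3-oxazolidin-2-one | O=C(N1[C@@H](C(C)C)COC1=O)[C@](C)(CCC(C)(C)O[Si](CC)(CC)CC)/C=C/C=C | intermediate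
14 | (2R,3E)-2-methyl-2-[3-methyl-3-(triethylsilyloxy)butyl]hexa-3,5-dien-1-ol | OC[C@](C)(CCC(C)(C)O[Si](CC)(CC)CC)/C=C/C=C | intermediate
15 | (2R,3E)-2-methyl-2-[3-methyl-3-(triethylsilyloxy)butyl]hexa-3,5-dienal | O=C[C@](C)(CCC(C)(C)O[Si](CC)(CC)CC)/C=C/C=C | intermediate
16 | 3-methylbut-3-en-2-one | CC(=O)C(C)=C | starting material
17 | enol diisopinocampheylborinate of 16 | C=C(C)C(=C)OB([C@@H]1C[C@@H]2C[C@H]([C@H]1C)C2(C)C)[C@@H]1C[C@@H]2C[C@H]([C@H]1C)C2(C)C | intermediate
18 | boron aldolate (O-diisopinocampheylboryl derivative of 19) | C=C(C)C(=O)C[C@@H](OB([C@@H]1C[C@@H]2C[C@H]([C@H]1C)C2(C)C)[C@@H]1C[C@@H]2C[C@H]([C@H]1C)C2(C)C)[C@](C)(CCC(C)(C)O[Si](CC)(CC)CC)/C=C/C=C | intermediate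
19 | (5R,6R,7E)-5-hydroxy-2,6-dimethyl-6-[3-methyl-3-(triethylsilyloxy)butyl]deca-1,7,9-trien-3-one | C=C(C)C(=O)C[C@@H](O)[C@](C)(CCC(C)(C)O[Si](CC)(CC)CC)/C=C/C=C | intermediate
20 | (5R,6R,7E)-5-(tert-butyldimethylsilyloxy)-2,6-dimethyl-6-[3-methyl-3-(triethylsilyloxy)butyl]deca-1,7,9-trien-3-one | C=C(C)C(=O)C[C@@H](O[Si](C)(C)C(C)(C)C)[C@](C)(CCC(C)(C)O[Si](CC)(CC)CC)/C=C/C=C | intermediate
21 | cis-fused octalone, (3R,4R,5S,10S): C1 ketone, C6=C7, 3α-(tert-butyldimethylsilyloxy), 4α,10α-dimethyl, 5α-H, 4β-[3-methyl-3-(triethylsilyloxy)butyl] | C1C=C[C@H]2[C@@](C)(CCC(C)(C)O[Si](CC)(CC)CC)[C@H](O[Si](C)(C)C(C)(C)C)CC(=O)[C@@]2(C)C1 | intermediate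
22 | C1 alcohol of 21 (both C1 epimers) | C1C=C[C@H]2[C@@](C)(CCC(C)(C)O[Si](CC)(CC)CC)[C@H](O[Si](C)(C)C(C)(C)C)CC(O)[C@@]2(C)C1 | intermediate
23 | O-phenyl thionocarbonate of 22 | C1C=C[C@H]2[C@@](C)(CCC(C)(C)O[Si](CC)(CC)CC)[C@H](O[Si](C)(C)C(C)(C)C)CC(OC(=S)Oc3ccccc3)[C@@]2(C)C1 | intermediate
24 | cis-octalin: C1 methylene, C6=C7, substituents as in 21 | C1C=C[C@H]2[C@@](C)(CCC(C)(C)O[Si](CC)(CC)CC)[C@H](O[Si](C)(C)C(C)(C)C)CC[C@@]2(C)C1 | intermediate
25 | enone: C8 ketone, C6=C7, otherwise as 24 | O=C1C=C[C@H]2[C@@](C)(CCC(C)(C)O[Si](CC)(CC)CC)[C@H](O[Si](C)(C)C(C)(C)C)CC[C@@]2(C)C1 | intermediate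
26 | lithium C8,C9-dienolate of 25 | [Li+].[O-]C=1C=C[C@H]2[C@@](C)(CCC(C)(C)O[Si](CC)(CC)CC)[C@H](O[Si](C)(C)C(C)(C)C)CC[C@@]2(C)C=1 | intermediate
27 | Mannich base: 25 with CH2NMe2 on C9 | O=C1C=C[C@H]2[C@@](C)(CCC(C)(C)O[Si](CC)(CC)CC)[C@H](O[Si](C)(C)C(C)(C)C)CC[C@@]2(C)C1CN(C)C | intermediate
28 | trimethylammonium iodide of 27 | O=C1C=C[C@H]2[C@@](C)(CCC(C)(C)O[Si](CC)(CC)CC)[C@H](O[Si](C)(C)C(C)(C)C)CC[C@@]2(C)C1C[N+](C)(C)C.[I-] | intermediate
29 | exocyclic dienone: C8 ketone, C6=C7, C9=C11H2 | O=C1C=C[C@H]2[C@@](C)(CCC(C)(C)O[Si](CC)(CC)CC)[C@H](O[Si](C)(C)C(C)(C)C)CC[C@@]2(C)C1=C | intermediate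
30 | methyl acetoacetate | COC(=O)CC(C)=O | starting material
31 | malonyl dichloride | O=C(Cl)CC(Cl)=O | starting material
32 | methyl 4-hydroxy-6-methyl-2-oxo-2H-pyran-5-carboxylate | COC(=O)c1c(C)oc(=O)cc1O | intermediate
33 | Michael adduct: C8 ketone, C6=C7, 9β-CH2 bound to C3′ of the 4-hydroxy-2-pyranone, 9α-H | O=C1C=C[C@H]2[C@@](C)(CCC(C)(C)O[Si](CC)(CC)CC)[C@H](O[Si](C)(C)C(C)(C)C)CC[C@@]2(C)[C@H]1Cc1c(O)c(C(=O)OC)c(C)oc1=O | intermediate
34 | as 33 with the pyranone as 2-methoxy-4-pyranone | O=C1C=C[C@H]2[C@@](C)(CCC(C)(C)O[Si](CC)(CC)CC)[C@H](O[Si](C)(C)C(C)(C)C)CC[C@@]2(C)[C@H]1Cc1c(OC)oc(C)c(C(=O)OC)c1=O | intermediate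
35 | saturated C8 ketone | O=C1CC[C@H]2[C@@](C)(CCC(C)(C)O[Si](CC)(CC)CC)[C@H](O[Si](C)(C)C(C)(C)C)CC[C@@]2(C)[C@H]1Cc1c(OC)oc(C)c(C(=O)OC)c1=O | intermediate
36 | C8 methylidene compound, 3α-OTBS, tertiary OTES | C=C1CC[C@H]2[C@@](C)(CCC(C)(C)O[Si](CC)(CC)CC)[C@H](O[Si](C)(C)C(C)(C)C)CC[C@@]2(C)[C@H]1Cc1c(OC)oc(C)c(C(=O)OC)c1=O | intermediate
37 | diol: 3α-OH and tertiary OH | C=C1CC[C@H]2[C@@](C)(CCC(C)(C)O)[C@H](O)CC[C@@]2(C)[C@H]1Cc1c(OC)oc(C)c(C(=O)OC)c1=O | intermediate
38 | hydroxy ketone: C3 ketone, tertiary OH | C=C1CC[C@H]2[C@@](C)(CCC(C)(C)O)C(=O)CC[C@@]2(C)[C@H]1Cc1c(OC)oc(C)c(C(=O)OC)c1=O | intermediate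
39 | keto formate: C3 ketone, tertiary formate | C=C1CC[C@H]2[C@@](C)(CCC(C)(C)OC=O)C(=O)CC[C@@]2(C)[C@H]1Cc1c(OC)oc(C)c(C(=O)OC)c1=O | intermediate
40 | CNP0292250.1, (3S,4R,5R,9S,10S): 3β-OH, 4α-methyl, 4β-(3-formyloxy-3-methylbutyl), 5α-H, 8-methylidene, 9β-CH2–pyranone, 10α-methyl | C=C1CC[C@H]2[C@@](C)(CCC(C)(C)OC=O)[C@@H](O)CC[C@@]2(C)[C@H]1Cc1c(OC)oc(C)c(C(=O)OC)c1=O | target

## Step count and least certain steps

Total: 26 steps. Longest linear sequence: 22 steps (steps 4–17 and 19–26, from crotonaldehyde 5). Steps 1–3 and step 18 are side branches.

**Step 12 (key step).** The exo mode may compete and give the trans-fused adduct, because the methyl group on the dienophile works against the endo preference of the carbonyl. The Lewis acid may also ionise the β-silyloxy ketone. Fallback: cyclise one step earlier, without metal and without the silyl ether. The fallback sets out from hydroxy trienone 19, which is heated in aqueous trifluoroethanol, where hydrogen bonding to the carbonyl and the hydrophobic effect speed the cycloaddition and favour the compact endo transition state. The free hydroxyl prefers the equatorial position for the same 1,3-diaxial reason. This gives the hydroxy octalone F1, which is silylated with TBSOTf and 2,6-lutidine and rejoins the route at 21.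

**Step 7.** C-alkylation may be slow, so that the sodium enolate decomposes, alkylation may occur at the remote carbon, or the facial bias may be weak because the tetrasubstituted enolate twists the auxiliary out of plane. Fallback: change the bond formed in the stereo-defining step, so that the side chain is already in place and methyl iodide is the electrophile. The fallback sets out from triflate 4 and crotonaldehyde 5. Triethyl phosphonoacetate is alkylated with triflate 4 (NaH, THF) to the phosphonate F2. Horner–Wadsworth–Emmons reaction with crotonaldehyde 5 gives the dienoate F3, and saponification gives the acid F4. The acid is joined to the (R)-enantiomer of the auxiliary to give the imide F5. NaN(SiMe3)2 and then MeI give the methylated imide F6; the roles of methyl and chain are exchanged, hence the antipodal auxiliary. LiBH4 reduction of this imide rejoins the route at alcohol 14.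

**Step 16.** Hydrogen abstraction at the tertiary C5–H, or oxygen delivery to C6, would give transposed enones, and over-oxidation is possible. Fallback: ene-type selenium chemistry, which attacks a methylene in preference to a methine. Starting from octalin 24, SeO2 (cat.) with tBuOOH gives the C8 allylic alcohol F7, and Dess–Martin oxidation rejoins the route at enone 25.

**Step 19.** The exocyclic dienone 29 may dimerise by hetero-Diels–Alder reaction before it is trapped, and protonation at C9 may be unselective. Fallback: reverse the polarity so that 29 is never made. The fallback sets out from enone 25 and hydroxypyranone 32. Enone 25 is converted with LiN(iPr)2 and Me3SiCl into the trimethylsilyl dienol ether F8. Condensation of 32 with paraformaldehyde forms the methylidene pyrandione F9 in the flask, and the dienol ether captures it at C9. This attack puts C11 on the convex face, so acidic work-up is followed by brief equilibration with DBU, which moves C11 into the equatorial position and rejoins the route at 33.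

**Step 26.** Reagent and substrate may be mismatched, so that hydride transfer to the α face is slow or unselective, and the formate may be lost during a long reaction. Fallback: give up reagent control. Ketone 39 is reduced quickly with NaBH4 and CeCl3 in MeOH at −78 °C, which spares the formate, and the epimers are separated. The 3α-alcohol F10 is returned to 39 by Dess–Martin oxidation for another pass, and the 3β-alcohol is 40.

## Further compounds

F1 | step 12 | hydroxy octalone (21 without the tert-butyldimethylsilyl group) | C1C=C[C@H]2[C@@](C)(CCC(C)(C)O[Si](CC)(CC)CC)[C@H](O)CC(=O)[C@@]2(C)C1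
F2 | step 7 | ethyl 2-(diethoxyphosphoryl)-5-methyl-5-(triethylsilyloxy)hexanoate | CCOC(=O)C(CCC(C)(C)O[Si](CC)(CC)CC)P(=O)(OCC)OCC
F3 | step 7 | ethyl (2E,4E)-2-[3-methyl-3-(triethylsilyloxy)butyl]hexa-2,4-dienoate | C/C=C/C=C(\CCC(C)(C)O[Si](CC)(CC)CC)C(=O)OCC
F4 | step 7 | (2E,4E)-2-[3-methyl-3-(triethylsilyloxy)butyl]hexa-2,4-dienoic acid | C/C=C/C=C(\CCC(C)(C)O[Si](CC)(CC)CC)C(=O)O
F5 | step 7 | (4R)-3-[(2E,4E)-2-[3-methyl-3-(triethylsilyloxy)butyl]hexa-2,4-dienoyl]-4-(propan-2-yl)-1,3-oxazolidin-2-one | C/C=C/C=C(\CCC(C)(C)O[Si](CC)(CC)CC)C(=O)N1[C@H](C(C)C)COC1=O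
F6 | step 7 | (4R)-3-[(2R,3E)-2-methyl-2-[3-methyl-3-(triethylsilyloxy)butyl]hexa-3,5-dienoyl]-4-(propan-2-yl)-1,3-oxazolidin-2-one | O=C(N1[C@H](C(C)C)COC1=O)[C@](C)(CCC(C)(C)O[Si](CC)(CC)CC)/C=C/C=C
F7 | step 16 | C8 allylic alcohol of 24 (both C8 epimers) | OC1C=C[C@H]2[C@@](C)(CCC(C)(C)O[Si](CC)(CC)CC)[C@H](O[Si](C)(C)C(C)(C)C)CC[C@@]2(C)C1
F8 | step 19 | trimethylsilyl dienol ether of 25 | C[Si](C)(C)OC=1C=C[C@H]2[C@@](C)(CCC(C)(C)O[Si](CC)(CC)CC)[C@H](O[Si](C)(C)C(C)(C)C)CC[C@@]2(C)C=1
F9 | step 19 | methyl 2-methyl-5-methylidene-4,6-dioxo-5,6-dihydro-4H-pyran-3-carboxylate | COC(=O)C1=C(C)OC(=O)C(=C)C1=O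
F10 | step 26 | 3α-hydroxy epimer of 40 | C=C1CC[C@H]2[C@@](C)(CCC(C)(C)OC=O)[C@H](O)CC[C@@]2(C)[C@H]1Cc1c(OC)oc(C)c(C(=O)OC)c1=O
A1 | alternative 1 | cis-fused enone with C8 methylidene and 9-CH2OTBS | C=C1CC[C@H]2CC(=O)C=C[C@@]2(C)[C@H]1CO[Si](C)(C)C(C)(C)C
A2 | alternative 1 | 4-[1-(tert-butyldimethylsilyloxy)-5-iodo-3-methylidenepentan-2-yl]-4-methylcyclohexa-2,5-dienone | ICCC(=C)[C@H](CO[Si](C)(C)C(C)(C)C)C1(C)C=CC(=O)C=C1
A3 | alternative 2 | C8 ketone with 9-CH2–(4-hydroxy-2-pyranone) arm | O=C1CC[C@H]2[C@@](C)(CCC(C)(C)O[Si](CC)(CC)CC)[C@@H](O[Si](C)(C)C(C)(C)C)CC[C@@]2(C)[C@H]1Cc1c(O)c(C(=O)OC)c(C)oc1=O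
A4 | alternative 2 | C8–C9 trimethylsilyl enol ether of the decalone | C[Si](C)(C)OC=1CC[C@H]2[C@@](C)(CCC(C)(C)O[Si](CC)(CC)CC)[C@@H](O[Si](C)(C)C(C)(C)C)CC[C@@]2(C)C=1
A5 | alternative 2 | formaldehyde | C=O
A6 | alternative 2 | methyl 2-methyl-5-methylidene-4,6-dioxo-5,6-dihydro-4H-pyran-3-carboxylate | COC(=O)C1=C(C)OC(=O)C(=C)C1=O
A7 | alternative 3 | cis-fused adduct with C9 ketone, C3 silyl enol ether and C4 methyl ester | C1CC[C@H]2[C@@H](C(=O)OC)C(O[Si](C)(C)C(C)(C)C)=CC[C@@]2(C)C1=O
A8 | alternative 3 | 2-methylcyclohex-2-en-1-one | CC1=CCCCC1=O
A9 | alternative 3 | methyl 3-(tert-butyldimethylsilyloxy)penta-2,4-dienoate | C=CC(O[Si](C)(C)C(C)(C)C)=CC(=O)OC
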